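Start with the epsilon run, which is the asked flask itself, followed up to 12.0 min.

all flasks: Q 2.1 µM

| charge | D | temperature | remark | time |
|---|---|---|---|---|
| epsilon | 0.094 M | 25 °C | the very flask that is asked about, followed so far |  |
| gamma | 0.047 M | 20 °C | run made earlier |  |
| flask | 0.094 M | 25 °C |  | 15 min |

- epsilon (time / min: E / %): 1.00: 62.6; 2.00: 68.0; 5.00: 71.9; 12.0: 77.1
- gamma (time / s: E / %): 15.0: 24.7; 40.0: 43.1; 80.0: 54.8; 120: 60.0

(standard deviation of a reading: 0.3 percentage points)

- removed E is counted in
- what was read earlier has a scatter of 0.3 percentage points, one standard deviation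
- steps that have been proposed: Q -> J; D + Q -> E + Q; D <-> X
- additions bring no volume worth counting

- Wednesday's: at 15 min add Q, 100% of the amount charged, then wait 8.0 min
- Sunday's: at 15 min raise the temperature by 10 K, then wait 8.0 min
- Friday's: at 15 min take out 90% of the E then present, then wait 8.0 min
- Monday's: change nothing and wait 8.0 min more

- E, in percent of the D first charged, at 15 min
- what to do for the largest gain in E; "none" if nothing gains more than 2 percentage points (Wednesday's / Sunday's / Friday's / Monday's / none)
- E present, with what was taken out counted in, in percent of the D first charged, after Wednesday's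
- E present, with what was taken out counted in, in percent of the D first charged, after Sunday's

E rises in a burst and then creeps. It gains 5.4 percentage points from 1.00 min to 2.00 min, 3.9 points from there to 5.00 min, and 5.2 points from there to 12.0 min. I leave the burst aside and look at the creep. Per minute, as a fraction of the charged D, its rate is 0.0130 min⁻¹ around 3.50 min and 0.00743 min⁻¹ around 8.50 min.

What I freeze is the share of its rate that the creep loses per minute, its fall-off λ. These two rates give λ = 0.112 min⁻¹. This is a reading, built from values that each scatter by 0.3 points. A rate falling in this way still has its rate divided by λ to deliver, and I call that the reserve.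

By my reckoning the reserve is 4.5 points at 12.0 min and 3.2 points at 15 min, so E at 15 min is 78.4%. Waiting 8.0 min more draws 1.9 points from the reserve, less than the 2 points that counts. No proposed step starts from E, so I expect Friday's to bring the same. In D + Q -> E + Q it is Q that comes out unchanged while D becomes E, so Q is a catalyst, and Q -> J is its deactivation. If that is what fades the creep, fresh Q renews the rate, and 21.6% of the charge is not yet E. So I choose Wednesday's, though λ gives no amount for it and none for Sunday's.

The forecast says 78.3%, Wednesday's, 85% and 80.3%, holding that “Fresh Q restarts the drain of X”.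

The flask gives 77.8%, and Wednesday's gains 5.2 points, more than Monday's or Friday's at 1.8 points and Sunday's at 0.31 points. That makes 83.1% after Wednesday's and 78.1% after Sunday's. Added to 77.8%, the reserve gives 81.0% for the same flask left until 150 min, which stands at 81.5%.

    Q → J (k = 0.00130 s⁻¹, Ea = 241 kJ mol⁻¹)
    D + Q → E + Q, rate k2*[D]^2*[Q]/(1 + ([D]/Kh2)^2) (0.160 M, k = 2.90 × 10⁵ M⁻² s⁻¹, Ea = 23.0 kJ mol⁻¹)
    D ⇌ X (K = 2.80, k = 0.00870 s⁻¹, Ea = 91.0 kJ mol⁻¹, ΔH = −18.0 kJ mol⁻¹)
    (constants at 25 °C)

D's use in making E runs at 3.0 times its forward loss to X at 0.259 min, but at 0.11 times that loss at 15.0 min. At that later time 31.0% of the catalyst is still Q, and the flask holds 16.7% as X beside 5.45% as D.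

The runs are simulated for an exercise, and the scatter is random.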